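Target forms from substrate and partner, one of each, while a catalyst turns over. You have these flasks, readings and questions:

common to all: free catalyst 0.0240 M

|  | substrate | partner | time |
|---|---|---|---|
| Tuesday's | 0.800 M | 0.800 M |  |
| Monday's | 0.480 M | 0.480 M |  |
| Wednesday's | 0.800 M | 1.60 M |  |
| Friday's | 2.40 M | 0.800 M |  |
| Thursday's | 2.40 M | 0.260 M | 5.7 h |

| run | time / h | [target] / M |
|---|---|---|
| Tuesday's run | 0.23 | 0.037 |
| Tuesday's run | 0.39 | 0.057 |
| Tuesday's run | 0.67 | 0.095 |
| Tuesday's run | 1.1 | 0.154 |
| Tuesday's run | 1.9 | 0.221 |
| Tuesday's run | 3.3 | 0.328 |
| Tuesday's run | 5.7 | 0.402 |
| Monday's run | 0.23 | 0.009 |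
| Monday's run | 0.39 | 0.023 |
| Monday's run | 0.67 | 0.047 |
| Monday's run | 1.1 | 0.072 |
| Monday's run | 1.9 | 0.115 |
| Monday's run | 3.3 | 0.179 |
| Monday's run | 5.7 | 0.221 |
| Wednesday's run | 0.23 | 0.058 |
| Wednesday's run | 0.39 | 0.079 |
| Wednesday's run | 0.67 | 0.143 |
| Wednesday's run | 1.1 | 0.203 |
| Wednesday's run | 1.9 | 0.308 |
| Wednesday's run | 3.3 | 0.423 |
| Wednesday's run | 5.7 | 0.524 |
| Friday's run | 0.23 | 0.102 |
| Friday's run | 0.39 | 0.154 |
| Friday's run | 0.67 | 0.249 |
| Friday's run | 1.1 | 0.367 |
| Friday's run | 1.9 | 0.494 |
| Friday's run | 3.3 | 0.565 |
| Friday's run | 5.7 | 0.572 |

(standard deviation of a reading: 0.006 M)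

- Overall: substrate + partner -> target, with free catalyst as catalyst.
- Constant volume, constant temperature.
- An order is taken over about fifteen percent of the charge, up and down.

- apparent order in [substrate] of the starting rate, round the charge of the Tuesday's run (the rate where two percent of its substrate have turned into target) (one fixed amount of target, the same in the runs compared)
- apparent order in [partner] of the starting rate, round the charge of the Tuesday's run (the rate where two percent of its substrate have turned into target)
- the Monday's run starts with 0.320 M less of substrate and of partner than the Tuesday's run, and with no target. Compared where both hold the same amount of substrate, once fifteen percent of what the Monday's run was charged with has turned into target, is the Monday's run faster, slower or alike (within a tenth)?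
- target in the Thursday's run at 5.7 h, as a share of the substrate charged

Look at Friday's run. Partner is the limiting reagent there, 0.800 M against 2.40 M of substrate, yet target reads 0.565 M at 3.3 h and 0.572 M at 5.7 h. So you have a plateau that doesn't match the charge: 0.228 M of partner isn't found in target.

Write the partner's balance: charge equals partner present, plus target, plus partner gone another way. My reading is that partner present has reached zero at Friday's plateau, and that the gap left by a first-order step of its own. Each partner then has two exits, to target at a rate constant per partner and to loss at a constant k, and the share reaching target is the first over the sum of both. Friday's first reading gives 0.554 h⁻¹ for the target exit. Holding that value, roughly, gives the partner's loss constant 0.221 h⁻¹.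

Now take Thursday's run, with Friday's substrate but 0.260 M of partner. The first readings of Wednesday's and Tuesday's runs give a partner order of 0.649. Thursday's target exit is therefore 0.823 h⁻¹, larger than Friday's. Holding both exits at these starting values through the run, I estimate its share at 0.788, which is 0.205 M of target, or 8.54 % of the substrate charged.

The forecast gives orders of 0.93 in substrate and 0.55 in partner, says Monday's run is faster, and puts Thursday's run at 9.2 %. Its ground for the stall differs from mine: “So the catalyst is dying, fastest at high substrate.” My share is lower than its figure, and my partner order is higher than its order.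

The flask gives 0.96 and 0.46 for the orders, faster for Monday's run, and 8.57 % for Thursday's run. The forecast's partner order is higher than this by a factor of 1.20. Thursday's figure is 0.206 M of target, or 0.791 of its partner charge, where 0.788 was reckoned.

    free catalyst + substrate → loaded catalyst + by-product (6.192 M⁻¹ h⁻¹)
    loaded catalyst + partner → target + free catalyst (63.72 M⁻¹ h⁻¹)
    partner → lost reagent (0.3078 h⁻¹)
    substrate + partner → target (0.1037 M⁻¹ h⁻¹)

Monday's run against Tuesday's shows the partner's loss. At 1.1 h Monday's run reads 0.072 M of target and so holds about 0.408 M of substrate, apart from what sits on the catalyst, which Tuesday's run reaches after making about 0.392 M. With 0.221 h⁻¹ and the target exit from Tuesday's first reading, held through the run, Tuesday's partner charge reckons to about 0.381 M of target, close to that amount. There Monday's run is faster than Tuesday's by a factor of 7.2 because of the step from partner to lost reagent; without that step the ratio is 1.0.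

The runs were computed for an exercise; the scatter is artificial.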